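**Compound numbering used throughout:** ring A is the phenol ring (C1 OH, C2 Br, C3 Br, C4 H, C5 Br, C6 O-aryl); ring B is the aryloxy ring (C1' ether oxygen, C2' Br, C4' Br).

## The problem

Compound 12 is two benzene rings held together by a single ether oxygen that links C6 of ring A to C1' of ring B. No ring has to be built and there is no stereocentre, so the whole task is control of position. Ring A carries the hydroxyl at C1, bromine at C2, C3 and C5 and the aryloxy group at C6, which leaves C4 as its only C–H; ring B carries bromine at C2' and C4'. The pattern of ring A is not what any single directing group would produce: C5 and C3 lie ortho and para to the ether oxygen, C2 lies ortho to the hydroxyl, and C4, para to the hydroxyl, has to stay free. The ether oxygen is flanked by the hydroxyl and C5–Br on one side and by C2'–Br on the other, so a late union of two fully brominated halves is hindered and, if a transition metal is used, must pick one carbon–halogen bond out of several. Once in place, the five aryl C–Br bonds exclude organolithium reagents, zerovalent palladium or nickel, dissolving metals and catalytic hydrogenation, and the free electron-rich phenol is prone to over-bromination and oxidation. The feature that opens the route is ring B: its bromines at C2' and C4' sit ortho and para to the oxygen on C1', exactly where a phenoxy ring takes up electrophilic bromine. Ring B can therefore travel as a plain phenyl group and be brominated at the end, provided ring A has by then been made inert.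

## Retrosynthesis

**12 from 11 (O–acetyl bond).** The free C1 hydroxyl cannot be present while ring B is brominated, because it would activate C4, the one open carbon of ring A. The last cut is therefore the removal of an electron-withdrawing mask from oxygen. An acetate is preferred to a methyl ether: it ties up the oxygen lone pair, and it comes off with hydroxide at room temperature instead of a Lewis acid. The forward reaction only has to cleave an ester without touching C–Br bonds.

**11 from 9 (C4'–Br and C2'–Br).** These two bonds are cut together because both lie at the positions a phenoxy ring brominates by itself. The neighbouring cut, the O–C1' ether bond of a fully brominated compound, would need a 2,4-dibromophenyl donor and a hindered coupling in the presence of C–Br bonds. Precursor 9 is simpler by two bromines and its ring B is unsubstituted phenyl. The forward reaction must brominate ring B before ring A and stop after the second substitution; the mono-brominated acetate 10 is passed through without isolation.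

**9 from 8 (O–acetyl bond).** Acetylation of phenol 8 is the point where ring A is switched off. The only demand is acylation of a hydroxyl flanked by bromine and phenoxy.

**8 from 7 (C2–Br).** C2–Br is the one ring A bromine that is meta to the ether oxygen, so it cannot come from the same directing group as the other two. It is ortho to the hydroxyl, and cutting it last on ring A lets the free phenol of 7 direct it. The forward bromination must choose the ortho carbon over C4 (para to the hydroxyl, between two bromines) and must leave the phenoxy ring alone.

**7 from 5 (O–CH3 bond).** The hydroxyl of 7 is stored as a methyl ether. This keeps the oxygen silent while its neighbour is arylated and lets its directing power be switched on only when C2 is to be brominated. The forward ether cleavage proceeds through borate 6 and must spare the diaryl ether.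

**5 from 3 and 4 (O–C1' bond).** The ether is cut at the phenyl side into phenol 3 and phenylboronic acid 4. The aryl donor is halogen-free, so an oxidative copper coupling at room temperature never has to discriminate between C–Br bonds, which an Ullmann or palladium coupling with an aryl halide partner would. The forward reaction must arylate an oxygen flanked by bromine and methoxy.

**3 from 1 (C3–Br and C5–Br in the numbering of 12).** Both bromines are para and ortho to the oxygen that becomes the ether, which is the free hydroxyl of guaiacol 1. Two successive electrophilic brominations, through monobromide 2, place them. The forward reaction relies on the hydroxyl outranking the methoxy group as director.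

## Roads not taken

**Alternative 1:** Ring A is taken apart across C5–C6 and C1–C2 (numbering of 12) into 3,5-dibromo-2H-pyran-2-one A1 and the alkynylboronate A2. The two alkyne carbons of A2 already carry the 2,4-dibromophenoxy group and a pinacolboryl group.
- Forward key step: A1 and A2 would undergo [4+2] cycloaddition, and the bridged lactone would lose its carboxyl bridge by cycloreversion to give arylboronate A3. Oxidation of the C–B bond would then give the C1 hydroxyl.
- Merits: C3–Br and C5–Br are fixed by construction and ring B arrives fully brominated. The polarity of an ynol ether should send its oxygen-bearing carbon to the pyrone carbon next to the carbonyl, as required.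
- Weak points: A2 belongs to a barely explored class. Aryloxyalkynes are normally made by strong-base elimination and metalation, which the two aryl bromines of A2 would not survive because of halogen–metal exchange. The cycloaddition needs heat that an ynol ether may not tolerate. A3 still lacks C2–Br, so the hydroxyl-directed ortho-bromination of step 4 would be needed anyway.
- Comparison: this road is more convergent on paper and leaves no doubt about C3 and C5. In practice it is longer (preparation of A1 and A2, cycloaddition, oxidation, bromination) and rests on two operations without close precedent. The chosen plan places the same two bromines by the textbook ortho/para bromination of a phenol.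

**Alternative 2:** All three C–Br bonds of ring A are cut at once, with an amino group placed temporarily on C4.
- Forward key step: aniline A4, with ring B already dibrominated, would be brominated at every open carbon of ring A to give A5. Diazotisation with reductive loss of nitrogen would restore C4–H, and ether cleavage would free the C1 hydroxyl.
- Merits: no positional choice is left on ring A, since every C–H is substituted, and the amino group occupies exactly the carbon that is the weak point of step 4. In this respect the road is better than the chosen plan.
- Weak points: the third bromine, at C2, is meta to nitrogen and is driven only by a methoxy group flanked on both sides, so the bromination may stall after two substitutions. A4 needs the hindered ether to be made with bromine already on ring B, that is, with a specially prepared aryl-transfer reagent or a metal coupling next to C–Br bonds. A nitro group has to be reduced without loss of bromine, and diazonium chemistry is added on a pentabromide.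
- Comparison: the step count is similar. Against the certainty on ring A, the chosen plan sets a halogen-free aryl donor, no nitrogen to introduce and destroy, and a ring B pattern that comes from innate directing effects.

**Alternative 3:** Ring B is cut across C1'–C2' and C5'–C6' into the ethynyl ether A6 of phenol 3 and pyrone A1.
- Forward key step: cycloaddition and cycloreversion would close ring B on the ether oxygen that is already in place and give A7. Demethylation and bromination at C2 would follow as in the chosen plan.
- Merits: the hindered O–C1' bond is never made by a coupling. C2'–Br and C4'–Br are fixed by the pyrone, so the degree of bromination of ring B is not in question. On that point this road is more secure than the chosen key step.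
- Weak points: A6 has to be made from 3 by strongly basic elimination chemistry in the presence of two aryl bromines. Aryl ethynyl ethers are sensitive to heat and moisture, while the cycloaddition needs heating. A1 is not a stock chemical.
- Comparison: with the preparation of A1 and A6 the sequence is no shorter. The chosen plan obtains the same 2',4' pattern in one operation from a cheap reagent; what it has to secure in exchange is the inertness of ring A and control of stoichiometry.

Key step: step 6

## Route

Step 1
Reactants: 1 guaiacol (2-methoxyphenol)
Product: 3 4,6-dibromo-2-methoxyphenol, via 4-bromo-2-methoxyphenol 2 (not isolated)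
Conditions: Br2 (2.05 equiv), AcOH, 10 °C to rt
Reagents that add atoms: bromine, BrBr
Why: Electrophilic aromatic bromination of a phenol; the free hydroxyl outranks the methoxy group as director, so the first bromine should enter para and the second ortho to the hydroxyl.

Step 2
Reactants: 3 4,6-dibromo-2-methoxyphenol; 4 phenylboronic acid
Product: 5 1,5-dibromo-3-methoxy-2-phenoxybenzene
Conditions: 4 (2.0 equiv), Cu(OAc)2 (1.0 equiv), pyridine (5 equiv), 4 Å MS, CH2Cl2, air, rt
Reagents that add atoms: none
Why: Chan–Lam coupling: the phenoxide and the phenyl group meet on divalent copper, oxidation to trivalent copper is followed by C–O reductive elimination. Ortho,ortho'-disubstituted halophenols are known substrates, and aryl C–Br bonds do not react with copper at room temperature.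

Step 3
Reactants: 5 1,5-dibromo-3-methoxy-2-phenoxybenzene
Product: 7 3,5-dibromo-2-phenoxyphenol, via dibromo(3,5-dibromo-2-phenoxyphenoxy)borane 6 (not isolated)
Conditions: BBr3 (1.5 equiv), CH2Cl2, −78 °C to rt; then H2O
Reagents that add atoms: none
Why: Lewis-acid cleavage of an aryl methyl ether: boron binds the methoxy oxygen and bromide removes the methyl group by SN2. The diaryl ether survives because neither of its carbons can undergo displacement.

Step 4
Reactants: 7 3,5-dibromo-2-phenoxyphenol
Product: 8 2,3,5-tribromo-6-phenoxyphenol
Conditions: NBS (1.0 equiv), i-Pr2NH (0.1 equiv), CH2Cl2, 0 °C
Reagents that add atoms: N-bromosuccinimide, O=C1CCC(=O)N1Br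
Why: Amine-mediated ortho-selective bromination of a phenol: the N-bromoamine formed in the flask is hydrogen-bonded to the hydroxyl and delivers bromine to the only free ortho carbon (C6 of 7, C2 of 12). The para carbon is shielded by two flanking bromines, and the phenoxy ring is far less nucleophilic than the phenol.

Step 5
Reactants: 8 2,3,5-tribromo-6-phenoxyphenol
Product: 9 2,3,5-tribromo-6-phenoxyphenyl acetate
Conditions: Ac2O (1.5 equiv), pyridine (3 equiv), DMAP (0.05 equiv), CH2Cl2, rt
Reagents that add atoms: acetic anhydride, CC(=O)OC(C)=O
Why: Nucleophile-catalysed O-acylation; the acylpyridinium ion is reactive enough for a hydroxyl flanked by bromine and phenoxy.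

Step 6
Reactants: 9 2,3,5-tribromo-6-phenoxyphenyl acetate
Product: 11 2,3,5-tribromo-6-(2,4-dibromophenoxy)phenyl acetate, via 2,3,5-tribromo-6-(4-bromophenoxy)phenyl acetate 10 (not isolated)
Conditions: Br2 (2.2 equiv), FeBr3 (0.05 equiv), CH2Cl2, 0 °C to rt, dark
Reagents that add atoms: bromine, BrBr
Why: Electrophilic aromatic substitution: FeBr3 polarises Br2, the phenoxy ring attacks it, and the arenium (Wheland) ion is stabilised by the lone pair of the ether oxygen, which only ring B can use well because ring A is electron-poor and twisted by substituents on both sides of the oxygen. The first bromine should enter at C4' (para, unhindered) to give 10 and the second at C2' (ortho) to give 11; the meta carbons receive no such stabilisation. The closest known reaction type is the Lewis-acid-catalysed ortho/para bromination of diaryl ethers, for example diphenyl ether to its 2,2',4,4'-tetrabromide. No ring is closed and no stereocentre is formed. Ring B must react before ring A, which is secured by the three bromines of ring A, by the acetate (its oxygen lone pair is engaged with the carbonyl group) and by the position of C4–H between two bromines and meta to the ether oxygen. The reaction must also stop at two bromines: the remaining activated carbon C6' lies on a ring that then carries two deactivating bromines and is twisted by the new C2' substituent, and the charge of Br2 is limited to slightly more than two equivalents.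

Step 7
Reactants: 11 2,3,5-tribromo-6-(2,4-dibromophenoxy)phenyl acetate
Product: 12 2,3,5-tribromo-6-(2,4-dibromophenoxy)phenol
Conditions: LiOH·H2O (3 equiv), THF/H2O (3:1), 0 °C to rt; then 1 M HCl
Reagents that add atoms: none
Why: Saponification of an aryl acetate; the electron-poor aryloxide is a good leaving group, and aryl bromides and the diaryl ether are inert to aqueous hydroxide at room temperature.

## Compound list

1 | guaiacol (2-methoxyphenol) | COc1ccccc1O | starting material
2 | 4-bromo-2-methoxyphenol | COc1cc(Br)ccc1O | intermediate
3 | 4,6-dibromo-2-methoxyphenol | COc1cc(Br)cc(Br)c1O | intermediate
4 | phenylboronic acid | OB(O)c1ccccc1 | starting material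
5 | 1,5-dibromo-3-methoxy-2-phenoxybenzene | COc1cc(Br)cc(Br)c1Oc1ccccc1 | intermediate
6 | dibromo(3,5-dibromo-2-phenoxyphenoxy)borane | BrB(Br)Oc1cc(Br)cc(Br)c1Oc1ccccc1 | intermediate
7 | 3,5-dibromo-2-phenoxyphenol | Oc1cc(Br)cc(Br)c1Oc1ccccc1 | intermediate
8 | 2,3,5-tribromo-6-phenoxyphenol | Oc1c(Br)c(Br)cc(Br)c1Oc1ccccc1 | intermediate
9 | 2,3,5-tribromo-6-phenoxyphenyl acetate | CC(=O)Oc1c(Br)c(Br)cc(Br)c1Oc1ccccc1 | intermediate
10 | 2,3,5-tribromo-6-(4-bromophenoxy)phenyl acetate | CC(=O)Oc1c(Br)c(Br)cc(Br)c1Oc1ccc(Br)cc1 | intermediate
11 | 2,3,5-tribromo-6-(2,4-dibromophenoxy)phenyl acetate | CC(=O)Oc1c(Br)c(Br)cc(Br)c1Oc1ccc(Br)cc1Br | intermediate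
12 | 2,3,5-tribromo-6-(2,4-dibromophenoxy)phenol | Oc1c(Br)c(Br)cc(Br)c1Oc1ccc(Br)cc1Br | target

## Step count and least certain steps

Total step count: 7. Longest linear sequence: 7 steps (1 to 12); phenylboronic acid 4 enters in step 2.

**Step 6 (key step).**
- What may go wrong: loss of control over the degree of bromination on ring B. The second, ortho substitution is much slower than the first, so the reaction may stall after the para substitution. Forcing it risks a third substitution at C6'. The Lewis acid and HBr may also strip the acetate, after which ring A would be brominated at C4.
- Fallback, setting out from 3 and returning at 12: ring B is brought in with both bromines attached. Phenol 3 is O-arylated with bis(2,4-dibromophenyl)iodonium chloride F1 (made from 1,3-dibromobenzene with (IO)2SO4 in H2SO4, then NaCl) in aqueous NaOH/dioxane at 80 °C. This is a metal-free aryl transfer from trivalent iodine that leaves C–Br bonds alone, and it gives 1,5-dibromo-2-(2,4-dibromophenoxy)-3-methoxybenzene F2 (the same compound as A7). BBr3 in CH2Cl2 cleaves the methyl ether to 3,5-dibromo-2-(2,4-dibromophenoxy)phenol F3. The ortho-selective bromination of step 4 (NBS, catalytic i-Pr2NH, CH2Cl2, 0 °C) then places the last bromine next to the hydroxyl and gives 12 directly; ring B, already dibrominated, is inert to NBS.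

**Step 4.**
- What may go wrong: poor positional control. Bromine may enter para to the hydroxyl (C4, between the two bromines) instead of ortho, or at both carbons, if hydrogen-bonded delivery does not dominate on this acidic, electron-poor phenol.
- Fallback, setting out from phenylboronic acid 4 and returning at 8: all three ring A bromines are fixed before the ether is made. Commercial 3-bromo-2-methoxyphenol F4 is dibrominated (Br2, AcOH, rt) ortho and para to its free hydroxyl, the only activated positions, to give 3,4,6-tribromo-2-methoxyphenol F5. Chan–Lam coupling of F5 with 4 under the conditions of step 2 gives 1,2,5-tribromo-3-methoxy-4-phenoxybenzene F6. BBr3 in CH2Cl2 then gives 8.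

**Step 2.**
- What may go wrong: slow C–O bond formation at an oxygen flanked by bromine and methoxy, so that protodeboronation and oxidative self-coupling of the boronic acid consume the aryl donor first.
- Fallback, setting out from 3 and returning at 5: metal-free O-phenylation with diphenyliodonium triflate and KOt-Bu in THF at rt to 40 °C. This is ligand coupling at trivalent iodine, which tolerates hindered phenoxides and aryl bromides. No new compound arises on the way.

## Further compounds

F1 | step 6 | bis(2,4-dibromophenyl)iodonium chloride | Brc1ccc([I+]c2ccc(Br)cc2Br)c(Br)c1.[Cl-]
F2 | step 6 | 1,5-dibromo-2-(2,4-dibromophenoxy)-3-methoxybenzene | COc1cc(Br)cc(Br)c1Oc1ccc(Br)cc1Br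
F3 | step 6 | 3,5-dibromo-2-(2,4-dibromophenoxy)phenol | Oc1cc(Br)cc(Br)c1Oc1ccc(Br)cc1Br
F4 | step 4 | 3-bromo-2-methoxyphenol | COc1c(Br)cccc1O
F5 | step 4 | 3,4,6-tribromo-2-methoxyphenol | COc1c(Br)c(Br)cc(Br)c1O
F6 | step 4 | 1,2,5-tribromo-3-methoxy-4-phenoxybenzene | COc1c(Br)c(Br)cc(Br)c1Oc1ccccc1
F0 | step 2 | none | none
A1 | alternative 1 | 3,5-dibromo-2H-pyran-2-one | O=C1OC=C(Br)C=C1Br
A2 | alternative 1 | 2-[(2,4-dibromophenoxy)ethynyl]-4,4,5,5-tetramethyl-1,3,2-dioxaborolane | CC1(C)OB(C#COc2ccc(Br)cc2Br)OC1(C)C
A3 | alternative 1 | 2-[3,5-dibromo-2-(2,4-dibromophenoxy)phenyl]-4,4,5,5-tetramethyl-1,3,2-dioxaborolane | CC1(C)OB(c2cc(Br)cc(Br)c2Oc2ccc(Br)cc2Br)OC1(C)C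
A4 | alternative 2 | 3-(2,4-dibromophenoxy)-4-methoxyaniline | COc1ccc(N)cc1Oc1ccc(Br)cc1Br
A5 | alternative 2 | 2,3,6-tribromo-5-(2,4-dibromophenoxy)-4-methoxyaniline | COc1c(Br)c(Br)c(N)c(Br)c1Oc1ccc(Br)cc1Br
A6 | alternative 3 | 1,5-dibromo-2-(ethynyloxy)-3-methoxybenzene | COc1cc(Br)cc(Br)c1OC#C
A7 | alternative 3 | 1,5-dibromo-2-(2,4-dibromophenoxy)-3-methoxybenzene | COc1cc(Br)cc(Br)c1Oc1ccc(Br)cc1Br
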